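The easy step first, since you want a quick number: I lay a line through the origin and the late readings. Your hunch is that dosing the starting material costs product. I doubt it.

| setting | Saturday's | Sunday's | Tuesday's | amber | blue | ochre | grey |
|---|---|---|---|---|---|---|---|
| starting material | 20 mM | 20 mM | 20 mM | 20 mM | 20 mM | 20 mM (fed, over 1.00 min) | 20 mM |
| protic impurity | 2 mM | 1 mM | 4 mM | 2.00 mM | 2.00 mM | 2.00 mM | 2.00 mM |
| free catalyst | 0.28 mol% | 0.28 mol% | 0.28 mol% | 0.28 mol% | 0.28 mol% | 0.28 mol% | 0.28 mol% |
| added ligand | 59 µM | 59 µM | 59 µM | 59 µM | 59 µM | 59 µM | 59 µM |
| remark | run made earlier | run made earlier | run made earlier | a closed flask charged with all of it at once and left for 2.0 min | one stirred flow tank at steady state, fed with the mixture as stated, mean residence time 2.0 min | all but starting material at the start; starting material goes in evenly over 1.00 min, the run ends at 2.0 min | a tube with plug flow, the mixed feed as stated, residence time 2.0 min |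
| time |  |  |  | 2.0 min |  | 2.0 min | 2.0 min |

| run | time / s | product / % |
|---|---|---|
| Saturday's | 10.0 | 0.6 |
| Saturday's | 15.0 | 3.0 |
| Saturday's | 25.0 | 4.8 |
| Saturday's | 40.0 | 8.1 |
| Saturday's | 80.0 | 12.6 |
| Saturday's | 120 | 21.5 |
| Sunday's | 10.0 | 1.6 |
| Sunday's | 15.0 | 4.2 |
| Sunday's | 25.0 | 4.9 |
| Sunday's | 40.0 | 8.5 |
| Sunday's | 80.0 | 12.4 |
| Tuesday's | 10.0 | 2.5 |
| Tuesday's | 15.0 | 3.5 |
| Tuesday's | 25.0 | 2.4 |
| Tuesday's | 40.0 | 7.2 |
| Tuesday's | 60.0 | 10.7 |
| Tuesday's | 80.0 | 13.6 |

(standard deviation of a reading: 1 percentage point)

- the stated concentrations are those of everything mixed, before any reaction; amounts are the same in each set-up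
- the numbers in the tables scatter by 1 percentage point (one standard deviation)
- the feed brings no volume worth counting
- the earlier runs were made in a closed, stirred flask

* the set-up with the highest amount of product at the outlet or at the end, in percent of the starting material put in ("none" if the first two lie within 2 percentage points) (amber / blue / ochre / grey / none)
* amount of product at the outlet or at the end, in percent of the starting material put in, amber
* amount of product at the outlet or at the end, in percent of the starting material put in, blue
* amount of product at the outlet or at the end, in percent of the starting material put in, ochre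
* amount of product at the outlet or at the end, in percent of the starting material put in, grey

At 80.0 s the runs read 12.4%, 12.6% and 13.6%, with protic impurity at 1 mM, 2 mM and 4 mM, so I pool them with Saturday's last reading. I divide the slope of that line by the loading. This gives the turnover rate T, the product made per second per catalyst charged: 0.602 s⁻¹.

My judgement is that the catalyst is saturated, which makes the rate zero-order. I take the binding of starting material as the fast step, so the catalyst stays in its round. The readings cannot prove this at such low conversion.

The charged catalyst is 56.0 µM, so the rate is 0.0337 mM s⁻¹, independent of c(starting material). Amber, blue and grey then each give 20.2%.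

Ochre is the test. Its feed brings 0.333 mM s⁻¹, ten times faster than the catalyst uses it. So c(starting material) builds up early, and I expect ochre just under 20.2%.

The forecast says 20.5% for amber, 18.9% for blue, 16.3% for ochre and 20.5% for grey, with best none: “I lean towards first order”. My ochre stands higher than that.

The flask gives 21.9% for amber, 21.9% for blue, 21.5% for ochre and 21.9% for grey, so best is none, and ochre lies 5.2 percentage points above the forecast.

    catalyst intermediate A → catalyst intermediate B (k = 11.7 s⁻¹)
    starting material + free catalyst → catalyst intermediate A (k = 9420 L mol⁻¹ s⁻¹)
    free catalyst + added ligand ⇌ idle complex (K = 32400 L mol⁻¹, k = 104 L mol⁻¹ s⁻¹)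
    catalyst intermediate B → free catalyst + product (k = 0.696 s⁻¹)
    starting material + protic impurity → quenched substrate (k = 7.28 L mol⁻¹ s⁻¹)

At the end of its feed, ochre holds 93.1% of its catalyst as catalyst intermediate B, the resting state, against 93.8% in amber at that moment. For the neighbour of amber with 0.07 mol% of free catalyst, T gives 5.06%, and that flask gives 5.49%.

(The readings were computed on assumed constants; noise was put on by code.)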